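The rate constants were drawn at random within sensible limits; the run is a simulation.

Temperature was what set these flasks apart, so I looked for one quantity that carries its effect on the share of target.

in all of them: solid substrate 0.10 M; catalyst 0.5 mol%; time 30 h
- beta: temperature 110 °C
- alpha: at 110 °C until 20 h, from then on at 85 °C
- gamma: temperature 85 °C

    starting material + catalyst → catalyst + target (k1 = 20 M⁻¹ min⁻¹, Ea1 = 49.0 kJ mol⁻¹)
    starting material + target → side product (k2 = 0.017 M⁻¹ min⁻¹, Ea2 = 84.0 kJ mol⁻¹)
    solid substrate ⇌ starting material, rate k3*(cs3 - [starting material]) while solid is left; crystals form when [starting material] > cs3 (cs3 = 0.092 M, k3 = 0.0029 min⁻¹)
    (constants at 110 °C)

- percent here means solid substrate units held: one side product counts as two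
- solid substrate is a solid; its amount is given per volume of the solution
- the constants hold at 110 °C; other temperatures follow from the activation energies
- at the start none of the solid substrate is in solution
- what has only dissolved of solid substrate counts as not reacted

- the flask that comes out highest in share of target in all that became target or side product, or "all alike" when all lie within 1.5 percentage points (beta / alpha / gamma / all alike)
- share of target in all that became target or side product, beta
- share of target in all that became target or side product, alpha
- share of target in all that became target or side product, gamma

Both steps consume dissolved starting material at first order, so c(starting material) cancels from their ratio and the pace of dissolving drops out of the split. That leaves two pseudo-first-order rates: the catalysed one, 0.0100 min⁻¹ at 110 °C, and the side step's constant times c(target). I divided the first by the side step's constant and got K = 0.588 M, the target concentration at which the side step would match the catalysed step, a selectivity factor in concentration units. Against K stands the charge, 0.10 M, the ceiling on c(target); their ratio r was 5.88.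

Integrating the split and keeping terms up to the square gave s + s·s/r = 1 for s, the share of target once the charge had reacted through, which was 87.1% at 110 °C. Cooling to 85 °C slows the side step by a factor of 6.3, more than the catalysed step's factor of 2.9, so K rose to 1.27 M, r to 12.7 and s to 93.1%.

Starting material's lifetime against the catalysed step was 1.67 h at 110 °C, but it arrives by dissolving. Taking c(starting material) where dissolving matches the catalysed step, I reckoned that dissolving the charge took about 8.06 h at 110 °C. Alpha's change at 20 h then came 7.15 lifetimes after that, so I expected alpha to match beta.

The forecast gave 86.1% for beta, 86.1% for alpha and 92.9% for gamma, putting gamma highest; it took the split as independent of dissolving, since “both steps are first order in dissolved starting material”. My beta figure stood 1 percentage point above its number.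

The simulation gave 86.0% for beta, 86.0% for alpha and 92.9% for gamma, with gamma highest. The neighbouring flask was alpha with 1.2 mol% of catalyst. At 110 °C its K became 1.41 M, so r was 14.1 and s came to 93.8%. The simulated neighbour ended at a share of 93.5%, with 6.48% of the charge as side product and 0% of the solid substrate left.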